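**Plan**

- Retrosynthesis: the four methoxymethyl (MOM) ethers come off last. Ring C is then cut in one operation at O1–C8a and C2–C3, giving MOM-protected vanillin (C2=O1) and a ring A 2-fluoroaryl α-alkoxy ketone, used as its enol silane.
- Enabling feature: in rings A and C, C8a is the β-carbon of the vinylogous ester O1–C8a=C4a–C4=O. With fluorine in place of O1, the enol silane C3=C4(OSiMe3)–C4a=C8a–F is a benzo-fused 1-fluoro-3-siloxy-diene. Aldol addition at C3 followed by addition–elimination at C8a is therefore a stepwise hetero-[4+2] addition with loss of Me3SiF.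
- The ring A fragment is cut at C4a–C4 (aryllithium plus amide) and at C6–CH2 (aryllithium plus prenyl bromide), back to the bis-MOM ether of 5-fluororesorcinol. Fluorine para to the prenyl group makes the two remaining ring positions equivalent, so a 6- versus 8-prenyl question cannot arise.
- Forward order: ring A is dressed (prenyl, then acyl), ring B arrives as the aldehyde, ring C is closed in the key step, and deprotection ends the route.
- Stereochemistry: C2 (R) comes from a chiral Lewis acid that selects the aldehyde face. C3 (R) comes from the anti aldol adduct and, independently, from the thermodynamic preference for the 2,3-trans arrangement. Ring closure does not break a bond at either centre.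

Key step: step 8

Remark: the two stereocentres are read as (2R,3R), a 2,3-trans dihydroflavonol. Positions are numbered as in a chroman-4-one (O1, C2, C3, C4, C4a, C5 to C8, C8a). 5-Fluorobenzene-1,3-diol is taken as a purchasable starting material.

**Route**

Step 1
Reactants: 1 5-fluorobenzene-1,3-diol
Product: 2 1-fluoro-3,5-bis(methoxymethoxy)benzene
Conditions: NaH, MOMCl, DMF, 0 °C to rt
Reagents that add atoms: chloromethyl methyl ether (MOMCl), COCCl
Why: Williamson-type O-alkylation of both phenoxides gives the bis-acetal, which later directs metalation and survives organolithiums, Lewis acid at low temperature and fluoride.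

Step 2
Reactants: 2 1-fluoro-3,5-bis(methoxymethoxy)benzene
Product: 4 5-fluoro-1,3-bis(methoxymethoxy)-2-(3-methylbut-2-en-1-yl)benzene, via aryllithium 3 (not isolated)
Conditions: n-BuLi, Et2O, 0 °C to rt; CuBr·SMe2 (10 mol%), prenyl bromide, –20 °C to rt
Reagents that add atoms: 1-bromo-3-methylbut-2-ene (prenyl bromide), CC(C)=CCBr
Why: Directed ortho-metalation under coordination control (weakly polar medium, no amine additive) should remove the proton flanked by the two chelating methoxymethoxy groups rather than one next to fluorine, and the aryllithium is allylated at the primary carbon (SN2) under copper catalysis.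

Step 3
Reactants: 5 methyl 2-hydroxyacetate
Product: 6 methyl 2-(methoxymethoxy)acetate
Conditions: MOMCl, i-Pr2NEt, CH2Cl2, 0 °C to rt
Reagents that add atoms: chloromethyl methyl ether (MOMCl), COCCl
Why: O-alkylation of the primary alcohol under amine base (acetal protection) caps the oxygen that becomes O3, so that it cannot later act as a nucleophile.

Step 4
Reactants: 6 methyl 2-(methoxymethoxy)acetate
Product: 7 2-(methoxymethoxy)-1-(morpholin-4-yl)ethan-1-one
Conditions: morpholine (neat), 80 °C
Reagents that add atoms: morpholine, C1COCCN1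
Why: Aminolysis of an α-alkoxy-activated methyl ester by a secondary amine gives the morpholine amide, an acylating agent that stops at the ketone stage.

Step 5
Reactants: 4 5-fluoro-1,3-bis(methoxymethoxy)-2-(3-methylbut-2-en-1-yl)benzene; 7 2-(methoxymethoxy)-1-(morpholin-4-yl)ethan-1-one
Product: 9 1-[6-fluoro-2,4-bis(methoxymethoxy)-3-(3-methylbut-2-en-1-yl)phenyl]-2-(methoxymethoxy)ethan-1-one, via aryllithium 8 (not isolated)
Conditions: n-BuLi, THF, –78 °C; then 7, –78 to –20 °C; H2O
Reagents that add atoms: none
Why: Directed ortho-metalation at one of the two equivalent remaining ring positions (each flanked by fluorine and an acetal oxygen, hence acidic) is run below the temperature of LiF loss, and acylation by the morpholine amide gives a chelated tetrahedral adduct that releases the ketone only on quench.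

Step 6
Reactants: 9 1-[6-fluoro-2,4-bis(methoxymethoxy)-3-(3-methylbut-2-en-1-yl)phenyl]-2-(methoxymethoxy)ethan-1-one
Product: 10 {[(1Z)-1-[6-fluoro-2,4-bis(methoxymethoxy)-3-(3-methylbut-2-en-1-yl)phenyl]-2-(methoxymethoxy)ethenyl]oxy}(trimethyl)silane
Conditions: LiN(SiMe3)2, Me3SiCl (in situ quench), THF, –78 °C; pentane, filtration, used crude
Reagents that add atoms: chlorotrimethylsilane, C[Si](C)(C)Cl
Why: Kinetic enolisation with in situ O-silylation gives the silyl enol ether, and lithium chelated between the enolate oxygen and the C3 acetal oxygen should give the Z isomer.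

Step 7
Reactants: 11 4-hydroxy-3-methoxybenzaldehyde (vanillin)
Product: 12 3-methoxy-4-(methoxymethoxy)benzaldehyde
Conditions: NaH, MOMCl, THF/DMF, 0 °C to rt
Reagents that add atoms: chloromethyl methyl ether (MOMCl), COCCl
Why: Williamson-type O-alkylation of the phenoxide blocks the 4'-phenol, which would otherwise quench the Lewis acid and open a quinone methide path for C2 epimerisation.

Step 8
Reactants: 10 {[(1Z)-1-[6-fluoro-2,4-bis(methoxymethoxy)-3-(3-methylbut-2-en-1-yl)phenyl]-2-(methoxymethoxy)ethenyl]oxy}(trimethyl)silane; 12 3-methoxy-4-(methoxymethoxy)benzaldehyde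
Product: 14 (2R,3R)-2-[3-methoxy-4-(methoxymethoxy)phenyl]-3,5,7-tris(methoxymethoxy)-6-(3-methylbut-2-en-1-yl)-2,3-dihydro-4H-chromen-4-one, via silyl aldol adduct 13 (not isolated)
Conditions: Sn(OTf)2 (30 mol%), 1-ethyl-2-(piperidin-1-ylmethyl)pyrrolidine (33 mol%, antipode giving 14), EtCN, –78 °C, slow addition of 10 and 12; then Bu4N[Ph3SiF2] (0.5 equiv), THF, –78 to 0 °C
Reagents that add atoms: none
Why: Proposed new method: the chiral diamine–Sn(OTf)2 Lewis acid binds aldehyde 12 and C3 of enol silane 10 adds through an open transition state (Mukaiyama aldol, C2–C3 bond) with silyl transfer to O1, giving 13; fluoride then turns the O1–SiMe3 group into a silicate or alkoxide that adds to C8a, the fluorine-bearing β-carbon of the C4 ketone, through a ketone-stabilised Meisenheimer complex, and the expelled fluoride carries the chain and ends as Me3SiF, so that 10 behaves overall as a benzo-fused 1-fluoro-3-siloxy-diene in a stepwise hetero-[4+2] addition. The closest known reaction types are the chiral diamine/divalent tin Mukaiyama aldol of α-alkoxy enol silanes with aromatic aldehydes, the Lewis acid siloxydiene–aldehyde route to dihydropyranones that passes through an aldol adduct, and the fluoride-catalysed SNAr of silyl ethers on activated aryl fluorides; their union on a ketone enol silane in one flask is what is new. Ring C closes in a 6-exo-trig addition–elimination at C8a, and because the C2–O1 bond is never broken C2 keeps the configuration set in the aldol stage. C2 (R) is controlled by the ligand, taken as whichever diamine antipode directs attack to the Si face of the aldehyde; C3 (R) follows from the anti adduct expected when the C3 acetal oxygen coordinates tin, and in any case from thermodynamic control, since a 2,3-cis isomer should epimerise at C3 (α to the ketone) to the diequatorial trans isomer under the mildly basic fluoride stage. The step needs attack at C8a only, which the single fluorine ortho to the ketone secures (the C5 and C7 acetal oxygens are not leaving groups, and the capped C3 oxygen cannot close a five-membered ring). It also needs ring closure to outrun retro-aldol cleavage, for which substoichiometric fluoride at low temperature, the intramolecular six-membered closure and the neutral product are relied on.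

Step 9
Reactants: 14 (2R,3R)-2-[3-methoxy-4-(methoxymethoxy)phenyl]-3,5,7-tris(methoxymethoxy)-6-(3-methylbut-2-en-1-yl)-2,3-dihydro-4H-chromen-4-one
Product: 15 (2R,3R)-3,5,7-trihydroxy-2-(4-hydroxy-3-methoxyphenyl)-6-(3-methylbut-2-en-1-yl)-2,3-dihydro-4H-chromen-4-one
Conditions: HCl (1.25 M in MeOH), MeOH/THF, 40 °C
Reagents that add atoms: none
Why: Acid-catalysed acetal exchange with methanol removes all four MOM groups as dimethoxymethane; the aryl methyl ether and the prenyl group are expected to survive this acidity, and the 2,3-trans arrangement is the thermodynamic one.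

**Compound list**

1 | 5-fluorobenzene-1,3-diol | Oc1cc(O)cc(F)c1 | starting material
2 | 1-fluoro-3,5-bis(methoxymethoxy)benzene | COCOc1cc(F)cc(OCOC)c1 | intermediate
3 | [4-fluoro-2,6-bis(methoxymethoxy)phenyl]lithium | [Li]c1c(OCOC)cc(F)cc1OCOC | intermediate
4 | 5-fluoro-1,3-bis(methoxymethoxy)-2-(3-methylbut-2-en-1-yl)benzene | COCOc1cc(F)cc(OCOC)c1CC=C(C)C | intermediate
5 | methyl 2-hydroxyacetate | COC(=O)CO | starting material
6 | methyl 2-(methoxymethoxy)acetate | COCOCC(=O)OC | intermediate
7 | 2-(methoxymethoxy)-1-(morpholin-4-yl)ethan-1-one | COCOCC(=O)N1CCOCC1 | intermediate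
8 | [6-fluoro-2,4-bis(methoxymethoxy)-3-(3-methylbut-2-en-1-yl)phenyl]lithium | COCOc1c([Li])c(F)cc(OCOC)c1CC=C(C)C | intermediate
9 | 1-[6-fluoro-2,4-bis(methoxymethoxy)-3-(3-methylbut-2-en-1-yl)phenyl]-2-(methoxymethoxy)ethan-1-one | COCOCC(=O)c1c(F)cc(OCOC)c(CC=C(C)C)c1OCOC | intermediate
10 | {[(1Z)-1-[6-fluoro-2,4-bis(methoxymethoxy)-3-(3-methylbut-2-en-1-yl)phenyl]-2-(methoxymethoxy)ethenyl]oxy}(trimethyl)silane | COCO/C=C(\O[Si](C)(C)C)c1c(F)cc(OCOC)c(CC=C(C)C)c1OCOC | intermediate
11 | 4-hydroxy-3-methoxybenzaldehyde (vanillin) | COc1cc(C=O)ccc1O | starting material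
12 | 3-methoxy-4-(methoxymethoxy)benzaldehyde | COCOc1ccc(C=O)cc1OC | intermediate
13 | (2R,3R)-1-[6-fluoro-2,4-bis(methoxymethoxy)-3-(3-methylbut-2-en-1-yl)phenyl]-3-[3-methoxy-4-(methoxymethoxy)phenyl]-2-(methoxymethoxy)-3-[(trimethylsilyl)oxy]propan-1-one | COCO[C@H]([C@H](O[Si](C)(C)C)c1ccc(OCOC)c(OC)c1)C(=O)c1c(F)cc(OCOC)c(CC=C(C)C)c1OCOC | intermediate
14 | (2R,3R)-2-[3-methoxy-4-(methoxymethoxy)phenyl]-3,5,7-tris(methoxymethoxy)-6-(3-methylbut-2-en-1-yl)-2,3-dihydro-4H-chromen-4-one | COc1cc([C@H]2Oc3cc(OCOC)c(CC=C(C)C)c(OCOC)c3C(=O)[C@@H]2OCOC)ccc1OCOC | intermediate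
15 | (2R,3R)-3,5,7-trihydroxy-2-(4-hydroxy-3-methoxyphenyl)-6-(3-methylbut-2-en-1-yl)-2,3-dihydro-4H-chromen-4-one | COc1cc([C@H]2Oc3cc(O)c(CC=C(C)C)c(O)c3C(=O)[C@@H]2O)ccc1O | target

Total step count: 9. Longest linear sequence: 6 steps (steps 1, 2, 5, 6, 8, 9).

**Steps most likely to fail**

Step 8 (proposed new method).
- What may go wrong: slow C–C bond formation by the hindered, twisted enol silane; leakage through an achiral silyl triflate-catalysed pathway or poor facial selectivity; retro-aldol cleavage of the desilylated aldolate before ring closure, which would erode the configuration at C2; base-mediated ring opening of the product.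
- Fallback, from 9 and 12, returning at 14: ketone 9 is deprotonated with LiN(SiMe3)2 in THF at –78 °C and added to 12 to give the racemic aldol adduct F1 as a mixture of diastereomers. K2CO3 in DMF at 50 °C closes ring C by SNAr with loss of fluoride and equilibrates C3, giving the racemic 2,3-trans chromanone F2. Preparative chromatography on a chiral stationary phase (amylose tris(3,5-dimethylphenylcarbamate)) separates 14 from the (2S,3S) enantiomer F3.

Step 2.
- What may go wrong: competing metalation next to fluorine, followed by LiF loss to an aryne, and allylation with allylic transposition.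
- Fallback, from 2, returning at 4: both fluorine-flanked positions are silylated with LiN(i-Pr)2 and Me3SiCl (in situ trapping, THF, –78 °C) to give the bis(trimethylsilyl) arene F4. n-BuLi can then remove only the proton between the two acetal oxygens, and CuBr·SMe2-catalysed coupling with prenyl bromide gives the prenylated bis(silyl) arene F5. Bu4NF in wet THF removes both silyl groups by protodesilylation to give 4.

Step 9.
- What may go wrong: acid-catalysed addition of the 5- or 7-hydroxyl to the prenyl double bond (chroman formation), slow cleavage of the aliphatic C3 acetal, and C2 epimerisation by ring opening once the 4'-phenol is free.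
- Fallback, from 14, returning at 15: Me2BBr in CH2Cl2 at –78 °C exchanges the four methoxymethyl ethers for bromomethyl ethers, giving the tetrakis(bromomethyl) ether F6. F6 is not isolated and is hydrolysed by NaHCO3 in aqueous THF to 15, so that no protic acid meets the prenylated phenol.

Further compounds
F1 | step 8 | 1-[6-fluoro-2,4-bis(methoxymethoxy)-3-(3-methylbut-2-en-1-yl)phenyl]-3-hydroxy-3-[3-methoxy-4-(methoxymethoxy)phenyl]-2-(methoxymethoxy)propan-1-one, racemic syn/anti mixture (centres undefined) | COCOC(C(O)c1ccc(OCOC)c(OC)c1)C(=O)c1c(F)cc(OCOC)c(CC=C(C)C)c1OCOC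
F2 | step 8 | racemic 2,3-trans-2-[3-methoxy-4-(methoxymethoxy)phenyl]-3,5,7-tris(methoxymethoxy)-6-(3-methylbut-2-en-1-yl)-2,3-dihydro-4H-chromen-4-one (both enantiomers) | COc1cc([C@H]2Oc3cc(OCOC)c(CC=C(C)C)c(OCOC)c3C(=O)[C@@H]2OCOC)ccc1OCOC.COc1cc([C@@H]2Oc3cc(OCOC)c(CC=C(C)C)c(OCOC)c3C(=O)[C@H]2OCOC)ccc1OCOC
F3 | step 8 | (2S,3S)-2-[3-methoxy-4-(methoxymethoxy)phenyl]-3,5,7-tris(methoxymethoxy)-6-(3-methylbut-2-en-1-yl)-2,3-dihydro-4H-chromen-4-one | COc1cc([C@@H]2Oc3cc(OCOC)c(CC=C(C)C)c(OCOC)c3C(=O)[C@H]2OCOC)ccc1OCOC
F4 | step 2 | [2-fluoro-4,6-bis(methoxymethoxy)-1,3-phenylene]bis(trimethylsilane) | COCOc1cc(OCOC)c([Si](C)(C)C)c(F)c1[Si](C)(C)C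
F5 | step 2 | [2-fluoro-4,6-bis(methoxymethoxy)-5-(3-methylbut-2-en-1-yl)-1,3-phenylene]bis(trimethylsilane) | COCOc1c(CC=C(C)C)c(OCOC)c([Si](C)(C)C)c(F)c1[Si](C)(C)C
F6 | step 9 | (2R,3R)-3,5,7-tris(bromomethoxy)-2-[4-(bromomethoxy)-3-methoxyphenyl]-6-(3-methylbut-2-en-1-yl)-2,3-dihydro-4H-chromen-4-one | COc1cc([C@H]2Oc3cc(OCBr)c(CC=C(C)C)c(OCBr)c3C(=O)[C@@H]2OCBr)ccc1OCBr
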